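The substrate is what we can time in this flask, charged at 0.30 M and stopped at 2.0 h, and two earlier runs at other charges give us the clock.

| flask | substrate | remark | time |
|---|---|---|---|
| amber | 0.15 M | run made earlier |  |
| red | 0.60 M | run made earlier |  |
| flask | 0.30 M |  | 2.0 h |

- amber (time / min: substrate / %, target / %): 8.00: 96, 2; 20.0: 89, 0; 40.0: 82, 4; 90.0: 63, 6
- red (time / min: substrate / %, target / %): 25.0: 88, 3; 50.0: 76, 2; 80.0: 64, 8; 90.0: 62, 7

(each reading ± 1.5 percentage points)

* share of the substrate used up at 2.0 h
* target at 2.0 h, in percent of the substrate charged
* intermediate at 2.0 h, in percent of the substrate charged
* isomer of the product A at 2.0 h, in percent of the substrate charged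



From the readings at 90.0 min, the substrate half-life comes to 2.25 h in the amber run and 2.17 h in the red run, though the charge rises by a factor of 4.00. The two readings behind these, 63% and 62%, each carry 1.5 percentage points of scatter, so we freeze one number for both runs: the substrate clock, the first-order half-life read from the two together, 2.21 h.

The first rung of the ladder is this clock. It is longer than the flask's 2.0 h, so by our reckoning the flask stops with 53.4% of its substrate remaining, about half of the charge, and 46.6% used up.

The second rung is the target, which gathers more slowly than the substrate goes: at 90.0 min the amber run reads 6% target against 37.0% of its substrate lost, and the red run reads 7% against 38.0%. By those readings, 31.0% of the amber charge stood in neither substrate nor target at that time.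

The forecast gives 47% used up, 10% target, 28% intermediate and 8% isomer of the product A. On the substrate it says: “The loss is therefore first order.”

The flask gives 48.0% used up, 10.2% target, 23.5% intermediate and 9.00% isomer of the product A.

    intermediate ⇌ target (K = 0.710, k = 0.0126 /min)
    substrate → intermediate (k = 0.00523 /min)
    target ⇌ isomer of the product B (K = 0.396, k = 0.00502 /min)
    intermediate ⇌ isomer of the product A (K = 17.0, k = 0.00475 /min)
    2 substrate → homo dimer (k = 1.70 × 10⁻⁵ /M/min)
    substrate + target → side product (k = 0.0145 /M/min)

At 2.00 h the flask holds 3.31% side product beside its 52% substrate, and the clock's 53.4% stands 1.4 points above that substrate. Held at the same charge and read at 5.0 h, the neighbouring flask keeps less substrate than the clock's 20.8%, namely 18.2%, with 9.96% side product.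

All runs stem from a simulated flask for an exercise; scatter was added.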